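**Retrosynthetic overview**

1. Target 30 (2-hexaprenyl-6-methoxy-3-methyl-1,4-benzoquinone; C1 and C4 are the carbonyls, C5 is the only ring CH) ⇒ phenol 29 by para-oxidation at C1 ⇒ resorcinol monosilyl ether 27 by O-methylation at C6 and desilylation at C4.
2. Key disconnection: the benzene ring of 27 ⇒ cyclobutenone 18 (a masked vinylketene that brings C3–Me, C2–hexaprenyl, C1 and C6) + siloxyacetylene 22 (brings C5–H and C4–O). One thermal benzannulation makes C5–C6 and C3–C4 and places every ring substituent with the complete C30 chain already attached.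
3. Enabling feature: the oxygens on C6 (methoxy) and C4 (carbonyl) stand 1,3 across the unsubstituted C5, a masked resorcinol. This is the pattern that results when a ketene carbonyl carbon and an ynol ether carbon end up on either side of the alkyne CH; the C1 oxygen, para to C4, is added afterwards.
4. 18 ⇐ 3-ethoxy-2-methylcyclobutenone 15 (ketene + 1-ethoxypropyne, [2+2]) + hexaprenyl chloride 11 (α-selective allylbarium addition); 11 ⇐ two farnesyl units (allylic sulfone alkylation, then desulfonylation).
5. Ring order: the four-membered ring (step 8) first, the six-membered carbocycle (step 11) second; no other ring is formed.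

Key step: step 11

Remark (assumption): (2E,6E)-farnesol, (2E,6E)-farnesyl bromide, 1-ethoxyprop-1-yne, acetyl chloride and acetylene are taken as commercial. The target has no stereocentre, so only the five E double bonds must be carried through.
Shorthand: hexaprenyl = (2E,6E,10E,14E,18E)-3,7,11,15,19,23-hexamethyltetracosa-2,6,10,14,18,22-hexaen-1-yl; farnesyl = (2E,6E)-3,7,11-trimethyldodeca-2,6,10-trien-1-yl; Tol = 4-methylphenyl; TIPS = triisopropylsilyl.

**Route**

Step 1
Reactants: 1 (2E,6E)-farnesol
Product: 2 (2E,6E)-farnesyl acetate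
Conditions: Ac2O, pyridine, DMAP (cat.), CH2Cl2, 0 °C to rt
Reagents that add atoms: acetic anhydride, CC(=O)OC(C)=O
Why: DMAP-catalysed O-acetylation (nucleophilic acyl substitution) of the primary allylic alcohol should be clean, and the acetate both protects the alcohol and deactivates the 2,3-alkene toward the allylic oxidation that follows.

Step 2
Reactants: 2 (2E,6E)-farnesyl acetate
Product: 3 (2E,6E,10E)-12-hydroxy-3,7,11-trimethyldodeca-2,6,10-trien-1-yl acetate
Conditions: SeO2 (cat.), t-BuOOH, salicylic acid (cat.), CH2Cl2, 0 °C to rt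
Reagents that add atoms: SeO2, O=[Se]=O (oxygen-transfer agent), regenerated by tert-butyl hydroperoxide, CC(C)(C)OO (stoichiometric oxygen source)
Why: Catalytic SeO2/t-BuOOH allylic oxidation (ene reaction, then [2,3]-sigmatropic shift) should attack the terminal, most electron-rich trisubstituted alkene at its (E)-methyl group, so that the 10E allylic alcohol follows from the mechanism while the acetate-deactivated 2,3-alkene is spared.

Step 3
Reactants: 3 (2E,6E,10E)-12-hydroxy-3,7,11-trimethyldodeca-2,6,10-trien-1-yl acetate
Product: 4 (2E,6E,10E)-12-bromo-3,7,11-trimethyldodeca-2,6,10-trien-1-yl acetate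
Conditions: CBr4, PPh3, CH2Cl2, 0 °C
Reagents that add atoms: carbon tetrabromide, BrC(Br)(Br)Br
Why: Appel bromination (SN2 displacement of the alkoxyphosphonium by bromide) should convert the primary allylic alcohol under neutral conditions that leave the acetate and the alkene geometries untouched.

Step 4
Reactants: 5 (2E,6E)-farnesyl bromide
Product: 6 (2E,6E)-farnesyl 4-methylphenyl sulfone
Conditions: TolSO2Na, DMF, rt
Reagents that add atoms: sodium 4-methylbenzenesulfinate, Cc1ccc(cc1)S(=O)[O-].[Na+]
Why: S-alkylation of the ambident sulfinate by the soft primary allylic bromide (SN2) in a dipolar aprotic solvent should give the allylic sulfone with the 2E geometry retained.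

Step 5
Reactants: 6 (2E,6E)-farnesyl 4-methylphenyl sulfone; 4 (2E,6E,10E)-12-bromo-3,7,11-trimethyldodeca-2,6,10-trien-1-yl acetate
Product: 8 racemic (2E,6E,10E,14E,18E)-3,7,11,15,19,23-hexamethyl-13-(4-methylphenylsulfonyl)tetracosa-2,6,10,14,18,22-hexaen-1-yl acetate, via lithiated sulfone 7 (not isolated)
Conditions: n-BuLi (1.0 equiv), THF/DMPU, −78 °C; then 4, −78 to −40 °C
Reagents that add atoms: none
Why: Alkylation of a sulfone-stabilised allylic carbanion, which should react at its α-carbon with the primary allylic bromide by SN2 far faster than with the acetate at low temperature, joins the two C15 units head to tail, and the new sulfone-bearing stereocentre is formed racemic and is removed in step 6.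

Step 6
Reactants: 8 racemic (2E,6E,10E,14E,18E)-3,7,11,15,19,23-hexamethyl-13-(4-methylphenylsulfonyl)tetracosa-2,6,10,14,18,22-hexaen-1-yl acetate
Product: 10 (2E,6E,10E,14E,18E)-hexaprenol, via hydroxy sulfone 9 (not isolated)
Conditions: LiBHEt3 (6 equiv), THF, 0 °C; then PdCl2(dppp) (5 mol%; dppp = 1,3-bis(diphenylphosphino)propane), 0 °C to rt
Reagents that add atoms: none
Why: Hydride should first cleave the acetate to the alkoxide of 9, which zerovalent palladium cannot ionise, and the palladium-catalysed allylic hydrogenolysis of the sulfone (π-allyl formation, hydride delivery to the less substituted terminus) should then remove the sulfonyl group with the trisubstituted alkene kept in place and E.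

Step 7
Reactants: 10 (2E,6E,10E,14E,18E)-hexaprenol
Product: 11 (2E,6E,10E,14E,18E)-hexaprenyl chloride
Conditions: N-chlorosuccinimide, Me2S, CH2Cl2, −30 to 0 °C
Reagents that add atoms: N-chlorosuccinimide, O=C1CCC(=O)N1Cl
Why: Corey–Kim chlorination (alkoxysulfonium formation, SN2 displacement by chloride) should turn the primary allylic alcohol into the chloride without allylic transposition or loss of the 2E geometry.

Step 8
Reactants: 12 1-ethoxyprop-1-yne; 13 acetyl chloride
Product: 15 3-ethoxy-2-methylcyclobut-2-en-1-one, via ketene 14 (not isolated)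
Conditions: Et3N, Et2O, 0 °C to rt
Reagents that add atoms: none
Why: Triethylamine should dehydrochlorinate acetyl chloride to ketene, which undergoes the regioselective [2+2] cycloaddition with the electron-rich ynol ether (ketene carbonyl carbon to the nucleophilic methyl-bearing alkyne carbon) to give the 3-alkoxycyclobutenone.

Step 9
Reactants: 11 (2E,6E,10E,14E,18E)-hexaprenyl chloride; 15 3-ethoxy-2-methylcyclobut-2-en-1-one
Product: 18 3-hexaprenyl-2-methylcyclobut-2-en-1-one, via hexaprenylbarium chloride 16 (not isolated), via cyclobutenol adduct 17 (not isolated)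
Conditions: BaI2, lithium biphenylide Li(C12H10) (2 equiv), THF, rt (gives activated Ba metal); 11, −78 °C; 15, −78 °C; then 1 M aq. HCl, Et2O, 0 °C
Reagents that add atoms: water, O (supplies the carbonyl oxygen in the hydrolysis)
Why: Allylbarium reagents made from allylic chlorides and activated barium at −78 °C add to carbonyl groups at the α-carbon with retention of alkene geometry (α-selective allylbarium carbonyl addition), and acid hydrolysis of the resulting β-ethoxy allylic alcohol with carbonyl transposition should give the 3-substituted cyclobutenone, the same product that conjugate addition with loss of ethoxide would give.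

Step 10
Reactants: 19 acetylene
Product: 22 (ethynyloxy)triisopropylsilane, via lithium acetylide 20 (not isolated), via lithium ethynolate 21 (not isolated)
Conditions: n-BuLi, THF, −78 °C (acetylene in excess); LiOOt-Bu (from t-BuOOH and LiN(SiMe3)2), −78 to 0 °C; then TIPSOTf, −78 °C
Reagents that add atoms: tert-butyl hydroperoxide (used as LiOOt-Bu), CC(C)(C)OO; triisopropylsilyl trifluoromethanesulfonate, CC(C)[Si](C(C)C)(C(C)C)OS(=O)(=O)C(F)(F)F
Why: Oxidation of a lithium acetylide to the ynolate by lithium tert-butyl peroxide followed by O-silylation with a bulky silyl triflate, which favours oxygen over carbon, is the standard entry to siloxyalkynes and is applied here to the parent acetylide.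

Step 11
Reactants: 18 3-hexaprenyl-2-methylcyclobut-2-en-1-one; 22 (ethynyloxy)triisopropylsilane
Product: 27 3-hexaprenyl-4-methyl-5-(triisopropylsilyloxy)phenol, via vinylketene 23 (not isolated), via vinylcyclobutenone adduct 24 (not isolated), via dienylketene 25 (not isolated), via cyclohexadienone 26 (not isolated)
Conditions: 22 (2 equiv), toluene (degassed), 80 °C, then 110 °C
Reagents that add atoms: none
Why: Heating should open cyclobutenone 18 by a 4π-electrocyclic reaction to vinylketene 23, which adds siloxyalkyne 22 in a regiospecific [2+2] cycloaddition (electrophilic ketene carbonyl carbon to the nucleophilic CH terminus of the ynol ether) to give vinylcyclobutenone 24, and 24 opens again (4π) to dienylketene 25, which closes to cyclohexadienone 26 and tautomerises to phenol 27. The closest known reaction type is the Danheiser benzannulation of cyclobutenones with trialkylsiloxyalkynes, which gives resorcinol monosilyl ethers. The six-membered ring is closed by 6π-electrocyclisation of the dienylketene, in effect an insertion of the two alkyne carbons into the acyl–alkenyl bond of the cyclobutenone, so that C5–C6 and C3–C4 of the later quinone are the two bonds made. No stereocentre is set: the quaternary centre of 24 is transient, and only the dienylketene isomer with ketene and vinyl groups cis can cyclise, the other returning through reversible ring-opening. The selectivity needed is regiochemical and chemoselective: the polarisation of ketene and ynol ether places the two oxygens 1,3 with the unsubstituted CH between them, the strongly nucleophilic siloxyalkyne in excess should outcompete the six unactivated trisubstituted chain alkenes and the product phenol for the ketene, and the neutral thermal conditions leave all E double bonds untouched.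

Step 12
Reactants: 27 3-hexaprenyl-4-methyl-5-(triisopropylsilyloxy)phenol
Product: 28 (3-hexaprenyl-5-methoxy-2-methylphenoxy)triisopropylsilane
Conditions: MeI, K2CO3, acetone, rt
Reagents that add atoms: iodomethane, CI
Why: Williamson O-methylation of the free phenol (SN2 on iodomethane) under mild carbonate conditions should leave the hindered aryl triisopropylsilyl ether in place and so fix the methoxy group on C6.

Step 13
Reactants: 28 (3-hexaprenyl-5-methoxy-2-methylphenoxy)triisopropylsilane
Product: 29 3-hexaprenyl-5-methoxy-2-methylphenol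
Conditions: TBAF, THF, 0 °C; aq. NH4Cl
Reagents that add atoms: none
Why: Fluoride-mediated cleavage of the aryl silyl ether (driven by Si–F bond formation) should release the C4 phenol without touching the methyl ether or the polyene chain.

Step 14
Reactants: 29 3-hexaprenyl-5-methoxy-2-methylphenol
Product: 30 2-hexaprenyl-6-methoxy-3-methyl-1,4-benzoquinone (target)
Conditions: (KSO3)2NO (2.5 equiv), aq. KH2PO4, acetone/THF–H2O, 0 °C to rt
Reagents that add atoms: potassium nitrosodisulfonate (Fremy's salt), [K+].[K+].[O-]S(=O)(=O)N([O])S(=O)(=O)[O-]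
Why: In the Teuber oxidation the nitrosodisulfonate radical abstracts the phenolic hydrogen, a second equivalent couples at the free para position (C1) and loss of imidodisulfonate should give the para-quinone, with a one-electron oxidant that is inert to isolated trisubstituted alkenes.

**Compound list**

1 | (2E,6E)-farnesol | OC/C=C(\C)CC/C=C(\C)CCC=C(C)C | starting material
2 | (2E,6E)-farnesyl acetate | CC(=O)OC/C=C(\C)CC/C=C(\C)CCC=C(C)C | intermediate
3 | (2E,6E,10E)-12-hydroxy-3,7,11-trimethyldodeca-2,6,10-trien-1-yl acetate | CC(=O)OC/C=C(\C)CC/C=C(\C)CC/C=C(\C)CO | intermediate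
4 | (2E,6E,10E)-12-bromo-3,7,11-trimethyldodeca-2,6,10-trien-1-yl acetate | CC(=O)OC/C=C(\C)CC/C=C(\C)CC/C=C(\C)CBr | intermediate
5 | (2E,6E)-farnesyl bromide | BrC/C=C(\C)CC/C=C(\C)CCC=C(C)C | starting material
6 | (2E,6E)-farnesyl 4-methylphenyl sulfone | Cc1ccc(cc1)S(=O)(=O)C/C=C(\C)CC/C=C(\C)CCC=C(C)C | intermediate
7 | lithiated sulfone (α-lithio derivative of 6) | [Li]C(/C=C(\C)CC/C=C(\C)CCC=C(C)C)S(=O)(=O)c1ccc(C)cc1 | intermediate
8 | racemic (2E,6E,10E,14E,18E)-3,7,11,15,19,23-hexamethyl-13-(4-methylphenylsulfonyl)tetracosa-2,6,10,14,18,22-hexaen-1-yl acetate | CC(=O)OC/C=C(\C)CC/C=C(\C)CC/C=C(\C)CC(/C=C(\C)CC/C=C(\C)CCC=C(C)C)S(=O)(=O)c1ccc(C)cc1 | intermediate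
9 | hydroxy sulfone, racemic (2E,6E,10E,14E,18E)-3,7,11,15,19,23-hexamethyl-13-(4-methylphenylsulfonyl)tetracosa-2,6,10,14,18,22-hexaen-1-ol | OC/C=C(\C)CC/C=C(\C)CC/C=C(\C)CC(/C=C(\C)CC/C=C(\C)CCC=C(C)C)S(=O)(=O)c1ccc(C)cc1 | intermediate
10 | (2E,6E,10E,14E,18E)-hexaprenol | OC/C=C(\C)CC/C=C(\C)CC/C=C(\C)CC/C=C(\C)CC/C=C(\C)CCC=C(C)C | intermediate
11 | (2E,6E,10E,14E,18E)-hexaprenyl chloride | ClC/C=C(\C)CC/C=C(\C)CC/C=C(\C)CC/C=C(\C)CC/C=C(\C)CCC=C(C)C | intermediate
12 | 1-ethoxyprop-1-yne | CC#COCC | starting material
13 | acetyl chloride | CC(Cl)=O | starting material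
14 | ketene | C=C=O | intermediate
15 | 3-ethoxy-2-methylcyclobut-2-en-1-one | CCOC1=C(C)C(=O)C1 | intermediate
16 | hexaprenylbarium chloride | Cl[Ba]C/C=C(\C)CC/C=C(\C)CC/C=C(\C)CC/C=C(\C)CC/C=C(\C)CCC=C(C)C | intermediate
17 | cyclobutenol adduct, racemic 3-ethoxy-1-hexaprenyl-2-methylcyclobut-2-en-1-ol (as its barium alkoxide) | CCOC1=C(C)C(O)(C/C=C(\C)CC/C=C(\C)CC/C=C(\C)CC/C=C(\C)CC/C=C(\C)CCC=C(C)C)C1 | intermediate
18 | 3-hexaprenyl-2-methylcyclobut-2-en-1-one | CC1=C(C/C=C(\C)CC/C=C(\C)CC/C=C(\C)CC/C=C(\C)CC/C=C(\C)CCC=C(C)C)CC1=O | intermediate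
19 | acetylene | C#C | starting material
20 | lithium acetylide | [Li]C#C | intermediate
21 | lithium ethynolate | [Li]OC#C | intermediate
22 | (ethynyloxy)triisopropylsilane | C#CO[Si](C(C)C)(C(C)C)C(C)C | intermediate
23 | vinylketene, 3-hexaprenyl-2-methylbuta-1,3-dien-1-one | O=C=C(C)C(=C)C/C=C(\C)CC/C=C(\C)CC/C=C(\C)CC/C=C(\C)CC/C=C(\C)CCC=C(C)C | intermediate
24 | vinylcyclobutenone adduct, racemic 4-methyl-4-(1-hexaprenylvinyl)-3-(triisopropylsilyloxy)cyclobut-2-en-1-one | O=C1C=C(O[Si](C(C)C)(C(C)C)C(C)C)C1(C)C(=C)C/C=C(\C)CC/C=C(\C)CC/C=C(\C)CC/C=C(\C)CC/C=C(\C)CCC=C(C)C | intermediate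
25 | dienylketene, 5-hexaprenyl-4-methyl-3-(triisopropylsilyloxy)hexa-1,3,5-trien-1-one with the ketene and vinyl groups cis on the central double bond | O=C=C/C(O[Si](C(C)C)(C(C)C)C(C)C)=C(/C)C(=C)C/C=C(\C)CC/C=C(\C)CC/C=C(\C)CC/C=C(\C)CC/C=C(\C)CCC=C(C)C | intermediate
26 | cyclohexadienone, 5-hexaprenyl-4-methyl-3-(triisopropylsilyloxy)cyclohexa-2,4-dien-1-one | O=C1C=C(O[Si](C(C)C)(C(C)C)C(C)C)C(C)=C(C/C=C(\C)CC/C=C(\C)CC/C=C(\C)CC/C=C(\C)CC/C=C(\C)CCC=C(C)C)C1 | intermediate
27 | 3-hexaprenyl-4-methyl-5-(triisopropylsilyloxy)phenol | Oc1cc(O[Si](C(C)C)(C(C)C)C(C)C)c(C)c(C/C=C(\C)CC/C=C(\C)CC/C=C(\C)CC/C=C(\C)CC/C=C(\C)CCC=C(C)C)c1 | intermediate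
28 | (3-hexaprenyl-5-methoxy-2-methylphenoxy)triisopropylsilane | COc1cc(O[Si](C(C)C)(C(C)C)C(C)C)c(C)c(C/C=C(\C)CC/C=C(\C)CC/C=C(\C)CC/C=C(\C)CC/C=C(\C)CCC=C(C)C)c1 | intermediate
29 | 3-hexaprenyl-5-methoxy-2-methylphenol | COc1cc(O)c(C)c(C/C=C(\C)CC/C=C(\C)CC/C=C(\C)CC/C=C(\C)CC/C=C(\C)CCC=C(C)C)c1 | intermediate
30 | 2-hexaprenyl-6-methoxy-3-methyl-1,4-benzoquinone | COC1=CC(=O)C(C)=C(C/C=C(\C)CC/C=C(\C)CC/C=C(\C)CC/C=C(\C)CC/C=C(\C)CCC=C(C)C)C1=O | target

**Step count**

Total: 14 steps. Longest linear sequence: 11 steps (1, 2, 3, 5, 6, 7, 9, 11, 12, 13, 14).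

**Steps most likely to fail, with fallbacks**

Step 9. The allylbarium may equilibrate before it adds, with loss of the 2E geometry and attack through the γ-carbon, or the addition to the vinylogous ester may be too slow at −78 °C. The fallback reverses the polarity and sets out from 15 and 11. Bu3SnLi (from Bu3SnH and LiN(i-Pr)2) in THF at −78 °C should add to the carbonyl group of 15 to give racemic 3-ethoxy-2-methyl-1-(tributylstannyl)cyclobut-2-en-1-ol F1, which is not isolated. Dilute aqueous HCl should convert F1 into 2-methyl-3-(tributylstannyl)cyclobut-2-en-1-one F2. Stille coupling of F2 with chloride 11 (Pd2(dba)3, tri(2-furyl)phosphine, THF/NMP, 45 °C) should join the less hindered allyl terminus to the ring with retention of the E geometry and come back to the route at 18.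

Step 10. Monolithium acetylide may disproportionate to dilithium acetylide and acetylene on warming, so that the peroxide oxidation stalls, and silylation at carbon may compete with silylation at oxygen. The fallback makes the ynolate by cycloreversion and sets out from commercial 3-phenylisoxazole in place of acetylene 19. Deprotonation at C5 with n-BuLi in THF at −78 °C should give 5-lithio-3-phenylisoxazole F3. On warming, F3 should fragment to benzonitrile and lithium ethynolate 21, where the fallback rejoins the route; TIPSOTf at −78 °C then gives 22.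

Step 11. Vinylketene 23 may be captured by the product phenol (aryl ester formation), the silyl group of 22 may shift thermally from oxygen to carbon to give a silylketene, or the ketene may dimerise or add to chain alkenes. The fallback builds the arene classically and attaches the chain last; it sets out from 11 and commercial 3-bromo-2-methylphenol. Silylation of this phenol with TIPSCl and imidazole in DMF should give (3-bromo-2-methylphenoxy)triisopropylsilane F4. Iridium-catalysed C–H borylation of F4 ([Ir(OMe)(cod)]2, 4,4'-di-tert-butyl-2,2'-bipyridine, B2pin2, THF, 70 °C) should take place at C5, the only C–H not ortho to a substituent, and give [3-bromo-2-methyl-5-(4,4,5,5-tetramethyl-1,3,2-dioxaborolan-2-yl)phenoxy]triisopropylsilane F5. Oxidation of F5 with NaBO3·4H2O in THF/H2O should give 3-bromo-4-methyl-5-(triisopropylsilyloxy)phenol F6. Methylation of F6 (MeI, K2CO3, acetone) should give (3-bromo-5-methoxy-2-methylphenoxy)triisopropylsilane F7. Bromine–lithium exchange on F7 (t-BuLi, THF, −78 °C) should give [3-methoxy-6-methyl-5-(triisopropylsilyloxy)phenyl]lithium F8. Transmetalation of F8 with CuBr·SMe2 and SN2-type allylation with 11 (−78 to 0 °C) should then return to the route at 28, by-passing 18, 22 and 27.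

**Further compounds**

F1 | step 9 | racemic 3-ethoxy-2-methyl-1-(tributylstannyl)cyclobut-2-en-1-ol | CCOC1=C(C)C(O)(C1)[Sn](CCCC)(CCCC)CCCC
F2 | step 9 | 2-methyl-3-(tributylstannyl)cyclobut-2-en-1-one | CC1=C(CC1=O)[Sn](CCCC)(CCCC)CCCC
F3 | step 10 | 5-lithio-3-phenylisoxazole | [Li]c1cc(no1)-c1ccccc1
F4 | step 11 | (3-bromo-2-methylphenoxy)triisopropylsilane | Cc1c(Br)cccc1O[Si](C(C)C)(C(C)C)C(C)C
F5 | step 11 | [3-bromo-2-methyl-5-(4,4,5,5-tetramethyl-1,3,2-dioxaborolan-2-yl)phenoxy]triisopropylsilane | Cc1c(Br)cc(cc1O[Si](C(C)C)(C(C)C)C(C)C)B1OC(C)(C)C(C)(C)O1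
F6 | step 11 | 3-bromo-4-methyl-5-(triisopropylsilyloxy)phenol | Cc1c(Br)cc(O)cc1O[Si](C(C)C)(C(C)C)C(C)C
F7 | step 11 | (3-bromo-5-methoxy-2-methylphenoxy)triisopropylsilane | COc1cc(Br)c(C)c(O[Si](C(C)C)(C(C)C)C(C)C)c1
F8 | step 11 | [3-methoxy-6-methyl-5-(triisopropylsilyloxy)phenyl]lithium | [Li]c1cc(OC)cc(O[Si](C(C)C)(C(C)C)C(C)C)c1C
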